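The slowness of this chemistry showed in the earlier runs. Incoming ligand works on the starting complex, capture agent turns what forms into trapped intermediate, and teal had reached just 43% after 20.0 min.

| flask | starting complex | incoming ligand | leaving ligand | protic impurity | capture agent | remark | time |
|---|---|---|---|---|---|---|---|
| teal | 20 mM | 80 mM | 10 mM | 20 mM | 20 mM | run made earlier |  |
| grey | 20 mM | 40 mM | 10 mM | 20 mM | 20 mM | run made earlier |  |
| ochre | 20 mM | 160 mM | 10 mM | 20 mM | 20 mM | run made earlier |  |
| blue | 20 mM | 80 mM | 20 mM | 20 mM | 20 mM | run made earlier |  |
| noon | 20 mM | 80.0 mM (fed, over 20 min) | 10.0 mM | 20.0 mM | 20.0 mM | all else is in the flask from the start; the feed brings no volume worth counting | 30 min |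
| dusk | 20 mM (fed, over 20 min) | 80.0 mM | 10.0 mM | 20.0 mM | 20.0 mM | all else is in the flask from the start; the feed brings no volume worth counting | 30 min |
| winter | 20 mM (in portions, 3, over 20 min) | 80.0 mM | 10.0 mM | 20.0 mM | 20.0 mM | first portion at the start, last at 20 min | 30 min |
| autumn | 20 mM | 80.0 mM | 10.0 mM | 20.0 mM | 20.0 mM | everything together at the start | 30 min |

- teal (time / min: trapped intermediate / %, complex with two exchanged / %): 1.33: 3, 0; 4.00: 9, 0; 6.00: 16, 1; 10.0: 24, 1; 15.0: 34, 3; 20.0: 43, 2
- grey (time / min: trapped intermediate / %, complex with two exchanged / %): 1.33: 0, 2; 4.00: 5, 0; 6.00: 12, 3; 10.0: 14, 0; 15.0: 15, 2; 20.0: 18, 0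
- ochre (time / min: trapped intermediate / %, complex with two exchanged / %): 1.33: 3, 0; 2.50: 10, 2; 4.00: 19, 3; 6.00: 28, 0; 10.0: 41, 7; 20.0: 64, 8
- blue (time / min: trapped intermediate / %, complex with two exchanged / %): 1.50: 1, 0; 5.00: 14, 2; 8.00: 22, 0; 12.0: 30, 0; 20.0: 39, 2

(scatter of a reading: 2 percentage points)



- the flask that comes out highest in amount of trapped intermediate, in percent of the starting complex charged, or "all alike" when all lie within 1.5 percentage points (noon / dusk / winter / autumn / all alike)
- trapped intermediate at the end, in percent of the starting complex charged, noon
- trapped intermediate at the end, in percent of the starting complex charged, dusk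
- trapped intermediate at the end, in percent of the starting complex charged, winter
- trapped intermediate at the end, in percent of the starting complex charged, autumn

I treated the loss of starting complex as pseudo-first-order. Writing each yield as one minus an exponential, teal's exponent at 20.0 min read 2.83 times grey's for twice the ligand charged, which fits the ligand left above the protic impurity: 60.0 mM against 20.0 mM. So I let the impurity take its own charge of ligand first, and from teal's last reading I read a free-ligand constant, 4.68 × 10⁻⁴ /mM/min: the yield is one minus the exponential of minus this constant times mean free ligand times time.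

I took autumn's free ligand as a steady 60.0 mM over 30 min, so I reckoned 57.0% of trapped intermediate. For noon I let the feed meet the impurity's demand by 5.00 min, and then let free ligand climb in a straight line to 60.0 mM at 20 min. Its mean is 35.0 mM, which gives 38.9%. In dusk the complex spends a mean 20.0 min in the flask, which gives 43.0%. Winter has the same mean, but its portions reckoned singly gave 41.5%, so using the mean cost 1.5 percentage points.

The forecast said autumn, with noon 42%, dusk 42%, winter 41% and autumn 52%: “Autumn wins.”

The flasks gave noon 39.4%, dusk 39.9%, winter 39.3% and autumn 53.7%, and autumn stood highest.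

    complex with one exchanged + capture agent → trapped intermediate (k = 0.890 /M/s)
    complex with two exchanged + incoming ligand ⇌ leaving ligand + complex with three exchanged (K = 1.30, k = 7.80 × 10⁻⁴ /M/s)
    starting complex + incoming ligand ⇌ leaving ligand + complex with one exchanged (K = 6.80, k = 0.00900 /M/s)
    complex with one exchanged + incoming ligand ⇌ leaving ligand + complex with two exchanged (K = 0.310, k = 0.0110 /M/s)
    protic impurity + incoming ligand → quenched reagent (k = 0.180 /M/s)
    leaving ligand → by-product carried off (k = 0.00210 /s)

My reckoning stood 3.3 points above autumn and 3.1 points above dusk. In autumn the protic impurity was at 0% by the end, with quenched reagent at 20.0 mM. I then took the neighbouring flask, autumn with 8.0 mM of protic impurity. I took its free ligand as a steady 72.0 mM, and the same constant gave 63.6%. That flask held 8.00 mM of quenched reagent at the end, and its trapped intermediate came to 59.1%.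

The numbers in the tables come from a simulation for an exercise; the scatter is artificial.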